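**Synthesis outline**

- Cuts: the two benzyl ethers and the silyl ether come off last. The strategic cut is C4–C5, the middle bond of the four-methylene tether C3–C6 (numbering as 1-aryltridecane: C2 acetoxy carbinol, C7 ketol carbinol, C8 ketone). Secondary cuts are C8–C9 (pentyl–carbonyl) and aryl–C1.
- Enabling feature: each carbinol carbon then carries a CH2–CH2 arm ending in a primary radical site. Each half is a 4-oxygenated butanoic acid minus CO2, that is, an opened 5-substituted γ-butyrolactone (five-membered ring, one ring oxygen), and both map onto one lactone acid.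
- Forward, ketol half (steps 1–5): Weinreb amide, lactone opening, silylation, pentyl Grignard addition (C8–C9), phthalimide ester.
- Forward, aryl half (steps 6–13): acid reduction, tosylate, epoxy ester, aryl Grignard epoxide opening (aryl–C1), acetate installation, phthalimide ester.
- Joining and stereochemistry: the halves are joined at C4–C5 in step 14, then desilylated and debenzylated; no ring is formed, the arene is bought. Both stereocentres are the one (R) centre of 5-oxotetrahydrofuran-2-carboxylic acid (D-glutamic acid series), whose C–O bond is never broken; no stereocentre is created.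

Key step: step 14

Remark on the chemistry (assumption): (R)-5-oxotetrahydrofuran-2-carboxylic acid and 1,3-bis(benzyloxy)-5-bromobenzene are taken as purchasable.

**Route**

Step 1
Reactants: 1 (R)-5-oxotetrahydrofuran-2-carboxylic acid
Product: 2 (R)-N-methoxy-N-methyl-5-oxotetrahydrofuran-2-carboxamide
Conditions: MeNHOMe·HCl (1.2 equiv), EDC·HCl (1.2 equiv), N-methylmorpholine (1.3 equiv), CH2Cl2, 0 °C → rt
Reagents that add atoms: N,O-dimethylhydroxylamine hydrochloride, Cl.CNOC
Why: Carbodiimide amide coupling (Weinreb amide formation) activates the acid as an O-acylisourea under nearly neutral conditions, so the α-oxygenated stereocentre, which cannot form an oxazolone, is not epimerised and the lactone is untouched.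

Step 2
Reactants: 2 (R)-N-methoxy-N-methyl-5-oxotetrahydrofuran-2-carboxamide
Product: 3 lithium (R)-4-hydroxy-5-[methoxy(methyl)amino]-5-oxopentanoate
Conditions: LiOH·H2O (1.0 equiv), THF/H2O (3:1), 0 °C; evaporate, azeotrope with toluene, use the dry salt directly
Reagents that add atoms: lithium hydroxide, [Li+].[OH-]
Why: Saponification of the five-membered lactone by one equivalent of hydroxide (acyl–oxygen cleavage, stereocentre untouched) should be much faster at 0 °C than attack on the N-methoxy-N-methylamide, and keeping the product as its carboxylate salt prevents relactonisation.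

Step 3
Reactants: 3 lithium (R)-4-hydroxy-5-[methoxy(methyl)amino]-5-oxopentanoate
Product: 5 (R)-4-(tert-butyldimethylsilyloxy)-5-[methoxy(methyl)amino]-5-oxopentanoic acid, via bis-silylated silyl ester 4 (not isolated)
Conditions: TBSCl (2.5 equiv), imidazole (5 equiv), DMF, rt; then K2CO3 (1.5 equiv), MeOH/THF/H2O, 0 °C; 0.5 M HCl to pH 4 at 0 °C
Reagents that add atoms: tert-butyldimethylsilyl chloride, CC(C)(C)[Si](C)(C)Cl
Why: Imidazole-mediated silylation caps both the hydroxyl and the carboxylate, and the far more labile silyl ester is then solvolysed selectively by carbonate in aqueous methanol, the standard way to turn a lactone into a silyloxy acid.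

Step 4
Reactants: 5 (R)-4-(tert-butyldimethylsilyloxy)-5-[methoxy(methyl)amino]-5-oxopentanoic acid; 6 n-pentyl bromide (1-bromopentane)
Product: 8 (R)-4-(tert-butyldimethylsilyloxy)-5-oxodecanoic acid, via pentylmagnesium bromide 7 (not isolated)
Conditions: Mg turnings, THF, 40 °C (6 → 7, 3.2 equiv); then 5, THF, −20 → 0 °C; sat. aq NH4Cl, then 1 M HCl to pH 3 at 0 °C
Reagents that add atoms: none
Why: Weinreb ketone synthesis, in which the first equivalent of Grignard reagent turns the acid into an unreactive magnesium carboxylate and the next adds to the amide to give a chelated tetrahedral intermediate that collapses only on quench, so neither over-addition nor enolisation of the α-silyloxy centre is expected; the enantiomeric purity is to be checked at this stage (chiral HPLC of the methyl ester).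

Step 5
Reactants: 8 (R)-4-(tert-butyldimethylsilyloxy)-5-oxodecanoic acid
Product: 9 1,3-dioxoisoindolin-2-yl (R)-4-(tert-butyldimethylsilyloxy)-5-oxodecanoate
Conditions: N-hydroxyphthalimide (1.1 equiv), DIC (1.1 equiv), DMAP (0.1 equiv), CH2Cl2, 0 °C → rt
Reagents that add atoms: N-hydroxyphthalimide, O=C1c2ccccc2C(=O)N1O
Why: Steglich-type carbodiimide esterification with N-hydroxyphthalimide is the routine way to a redox-active ester and does not touch the silyloxy ketone.

Step 6
Reactants: 1 (R)-5-oxotetrahydrofuran-2-carboxylic acid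
Product: 10 (R)-5-(hydroxymethyl)dihydrofuran-2(3H)-one
Conditions: BH3·SMe2 (1.2 equiv), THF, 0 °C → rt; MeOH quench
Reagents that add atoms: none
Why: Borane reduces a carboxylic acid through its acyloxyborane far faster than a lactone, a well-established chemoselective reduction that leaves the stereocentre alone.

Step 7
Reactants: 10 (R)-5-(hydroxymethyl)dihydrofuran-2(3H)-one
Product: 11 [(R)-5-oxotetrahydrofuran-2-yl]methyl 4-methylbenzenesulfonate
Conditions: TsCl (1.2 equiv), pyridine (3 equiv), CH2Cl2, 0 °C → rt
Reagents that add atoms: p-toluenesulfonyl chloride, Cc1ccc(cc1)S(Cl)(=O)=O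
Why: Sulfonylation of an unhindered primary alcohol is reliable and gives a crystalline tosylate.

Step 8
Reactants: 11 [(R)-5-oxotetrahydrofuran-2-yl]methyl 4-methylbenzenesulfonate
Product: 13 methyl (R)-4,5-epoxypentanoate, via ring-opened hydroxy tosylate 12 (not isolated)
Conditions: NaOMe (1.05 equiv), MeOH, 0 °C → rt
Reagents that add atoms: sodium methoxide, [Na+].[O-]C
Why: Methoxide transesterification opens the lactone to the methyl ester alkoxide, which closes the epoxide by intramolecular Williamson-type SN2 displacement of the primary tosylate; the C–O bond at the stereocentre is not broken, so the (R) configuration is carried over.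

Step 9
Reactants: 13 methyl (R)-4,5-epoxypentanoate; 14 bromoarene 1,3-bis(benzyloxy)-5-bromobenzene
Product: 17 (R)-5-[3,5-bis(benzyloxy)benzyl]dihydrofuran-2(3H)-one, via arylmagnesium bromide 15 (not isolated), via open-chain hydroxy ester 16 (not isolated)
Conditions: Mg turnings (I2 to start), THF, 50 °C (14 → 15, 1.3 equiv); CuI (10 mol %), then 13, THF, −40 → −20 °C; sat. aq NH4Cl; then TsOH·H2O (5 mol %), toluene, rt
Reagents that add atoms: none
Why: Copper-catalysed Grignard opening of a terminal epoxide occurs by SN2 attack at the unsubstituted carbon and at low temperature outruns addition to the methyl ester, the stereocentre is not involved, and the γ-hydroxy ester then lactonises under acid catalysis.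

Step 10
Reactants: 17 (R)-5-[3,5-bis(benzyloxy)benzyl]dihydrofuran-2(3H)-one
Product: 18 potassium (R)-5-[3,5-bis(benzyloxy)phenyl]-4-hydroxypentanoate
Conditions: KOH (1.05 equiv), MeOH/H2O (4:1), rt; evaporate, azeotrope with toluene, use the dry salt directly
Reagents that add atoms: potassium hydroxide, [K+].[OH-]
Why: Saponification of the γ-lactone gives the hydroxy carboxylate, which stays open as long as it is kept as the salt.

Step 11
Reactants: 18 potassium (R)-5-[3,5-bis(benzyloxy)phenyl]-4-hydroxypentanoate
Product: 20 allyl (R)-4-acetoxy-5-[3,5-bis(benzyloxy)phenyl]pentanoate, via hydroxy allyl ester 19 (not isolated)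
Conditions: allyl bromide (1.5 equiv), DMF, rt; then Ac2O (3 equiv), pyridine (6 equiv), DMAP (0.1 equiv), 0 °C → rt, same flask
Reagents that add atoms: allyl bromide, C=CCBr; acetic anhydride, CC(=O)OC(C)=O
Why: SN2 O-alkylation of the carboxylate in DMF gives the allyl ester, and DMAP-catalysed acetylation of the free secondary hydroxyl in the same flask should be much faster than its lactonisation, so the open chain is locked in as the acetate.

Step 12
Reactants: 20 allyl (R)-4-acetoxy-5-[3,5-bis(benzyloxy)phenyl]pentanoate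
Product: 21 (R)-4-acetoxy-5-[3,5-bis(benzyloxy)phenyl]pentanoic acid
Conditions: Pd(PPh3)4 (3 mol %), morpholine (3 equiv), THF, rt; 1 M KHSO4 work-up
Reagents that add atoms: none
Why: Tsuji–Trost deallylation, in which zerovalent palladium ionises the allyl ester to a π-allyl complex that morpholine intercepts, frees the acid under conditions that leave the secondary acetate and the benzyl ethers alone.

Step 13
Reactants: 21 (R)-4-acetoxy-5-[3,5-bis(benzyloxy)phenyl]pentanoic acid
Product: 22 1,3-dioxoisoindolin-2-yl (R)-4-acetoxy-5-[3,5-bis(benzyloxy)phenyl]pentanoate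
Conditions: N-hydroxyphthalimide (1.1 equiv), DIC (1.1 equiv), DMAP (0.1 equiv), CH2Cl2, 0 °C → rt
Reagents that add atoms: N-hydroxyphthalimide, O=C1c2ccccc2C(=O)N1O
Why: The same Steglich-type carbodiimide esterification as in step 5 converts the acid into its redox-active ester.

Step 14
Reactants: 9 1,3-dioxoisoindolin-2-yl (R)-4-(tert-butyldimethylsilyloxy)-5-oxodecanoate; 22 1,3-dioxoisoindolin-2-yl (R)-4-acetoxy-5-[3,5-bis(benzyloxy)phenyl]pentanoate
Product: 23 (2R,7R)-1-[3,5-bis(benzyloxy)phenyl]-7-(tert-butyldimethylsilyloxy)-8-oxotridecan-2-yl acetate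
Conditions: 9 (2.5 equiv), 22 (1.0 equiv), NiCl2·6H2O (20 mol %), 2,2':6',2''-terpyridine (20 mol %), AgNO3 (0.3 equiv), NMP, undivided cell, Mg anode, reticulated vitreous carbon cathode, constant current, rt; aq NH4Cl work-up
Reagents that add atoms: none
Why: Cathodically generated low-valent nickel–terpyridine species transfer an electron to each N-acyloxyphthalimide, which fragments to phthalimide anion, CO2 and a primary alkyl radical; nickel captures the two radicals in turn and the dialkylnickel reductively eliminates the C4–C5 bond, with the magnesium anode as electron source and the silver deposit on the cathode tempering direct reduction of the esters. The closest known reaction type is the nickel-electrocatalytic doubly decarboxylative C(sp3)–C(sp3) cross-coupling of two redox-active esters, established for pairs of unhindered primary acids and tolerant of ketones, esters, silyl ethers and benzyl ethers. No ring is closed and no stereocentre is formed; each existing centre is separated from its radical carbon by one CH2, and its oxygen is one position too remote for β-elimination from the alkylnickel, so both pass through unchanged. The step needs cross- over homo-coupling selectivity, which the two alike primary radicals cannot supply, so it is enforced by using 9 (the shorter half) in 2.5-fold excess and separating the two symmetrical dimers, which differ clearly in polarity from 23. Chemoselectivity follows from the phthalimide esters being reduced at far less negative potential than the dialkyl ketone, the acetate and the benzyl ethers, and the base-free reductive mode is preferred to anodic Kolbe coupling because the bis(benzyloxy)arene would be oxidised at Kolbe potentials.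

Step 15
Reactants: 23 (2R,7R)-1-[3,5-bis(benzyloxy)phenyl]-7-(tert-butyldimethylsilyloxy)-8-oxotridecan-2-yl acetate
Product: 24 (2R,7R)-1-[3,5-bis(benzyloxy)phenyl]-7-hydroxy-8-oxotridecan-2-yl acetate
Conditions: HF·pyridine, pyridine, THF, 0 °C → rt
Reagents that add atoms: none
Why: Fluoride-driven desilylation under pyridine-buffered, mildly acidic conditions removes the silyl ether without the base that could epimerise or transpose the α-ketol or cleave the acetate.

Step 16
Reactants: 24 (2R,7R)-1-[3,5-bis(benzyloxy)phenyl]-7-hydroxy-8-oxotridecan-2-yl acetate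
Product: 25 (2R,7R)-1-(3,5-dihydroxyphenyl)-7-hydroxy-8-oxotridecan-2-yl acetate (CNP0374719.1)
Conditions: H2 (1 atm), Pd/C (10 wt % Pd), EtOAc, rt
Reagents that add atoms: none
Why: Catalytic hydrogenolysis cleaves the two aryl benzyl ethers under neutral conditions, while the acetate (homobenzylic, not benzylic), the ketone and the α-ketol are not reduced over palladium at atmospheric pressure.

**Compound list**

1 | (R)-5-oxotetrahydrofuran-2-carboxylic acid | OC(=O)[C@H]1CCC(=O)O1 | starting material
2 | (R)-N-methoxy-N-methyl-5-oxotetrahydrofuran-2-carboxamide | CON(C)C(=O)[C@H]1CCC(=O)O1 | intermediate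
3 | lithium (R)-4-hydroxy-5-[methoxy(methyl)amino]-5-oxopentanoate | CON(C)C(=O)[C@H](O)CCC(=O)[O-].[Li+] | intermediate
4 | tert-butyldimethylsilyl (R)-4-(tert-butyldimethylsilyloxy)-5-[methoxy(methyl)amino]-5-oxopentanoate | CON(C)C(=O)[C@H](O[Si](C)(C)C(C)(C)C)CCC(=O)O[Si](C)(C)C(C)(C)C | intermediate
5 | (R)-4-(tert-butyldimethylsilyloxy)-5-[methoxy(methyl)amino]-5-oxopentanoic acid | CON(C)C(=O)[C@H](O[Si](C)(C)C(C)(C)C)CCC(=O)O | intermediate
6 | 1-bromopentane | CCCCCBr | starting material
7 | pentylmagnesium bromide | CCCCC[Mg]Br | intermediate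
8 | (R)-4-(tert-butyldimethylsilyloxy)-5-oxodecanoic acid | CCCCCC(=O)[C@H](O[Si](C)(C)C(C)(C)C)CCC(=O)O | intermediate
9 | 1,3-dioxoisoindolin-2-yl (R)-4-(tert-butyldimethylsilyloxy)-5-oxodecanoate | CCCCCC(=O)[C@H](O[Si](C)(C)C(C)(C)C)CCC(=O)ON1C(=O)c2ccccc2C1=O | intermediate
10 | (R)-5-(hydroxymethyl)dihydrofuran-2(3H)-one | OC[C@H]1CCC(=O)O1 | intermediate
11 | [(R)-5-oxotetrahydrofuran-2-yl]methyl 4-methylbenzenesulfonate | Cc1ccc(cc1)S(=O)(=O)OC[C@H]1CCC(=O)O1 | intermediate
12 | methyl (R)-4-hydroxy-5-(tosyloxy)pentanoate | COC(=O)CC[C@@H](O)COS(=O)(=O)c1ccc(C)cc1 | intermediate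
13 | methyl (R)-4,5-epoxypentanoate | COC(=O)CC[C@@H]1CO1 | intermediate
14 | 1,3-bis(benzyloxy)-5-bromobenzene | Brc1cc(OCc2ccccc2)cc(OCc2ccccc2)c1 | starting material
15 | 3,5-bis(benzyloxy)phenylmagnesium bromide | Br[Mg]c1cc(OCc2ccccc2)cc(OCc2ccccc2)c1 | intermediate
16 | methyl (R)-5-[3,5-bis(benzyloxy)phenyl]-4-hydroxypentanoate | COC(=O)CC[C@@H](O)Cc1cc(OCc2ccccc2)cc(OCc2ccccc2)c1 | intermediate
17 | (R)-5-[3,5-bis(benzyloxy)benzyl]dihydrofuran-2(3H)-one | O=C1CC[C@H](Cc2cc(OCc3ccccc3)cc(OCc3ccccc3)c2)O1 | intermediate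
18 | potassium (R)-5-[3,5-bis(benzyloxy)phenyl]-4-hydroxypentanoate | [K+].[O-]C(=O)CC[C@@H](O)Cc1cc(OCc2ccccc2)cc(OCc2ccccc2)c1 | intermediate
19 | allyl (R)-5-[3,5-bis(benzyloxy)phenyl]-4-hydroxypentanoate | C=CCOC(=O)CC[C@@H](O)Cc1cc(OCc2ccccc2)cc(OCc2ccccc2)c1 | intermediate
20 | allyl (R)-4-acetoxy-5-[3,5-bis(benzyloxy)phenyl]pentanoate | C=CCOC(=O)CC[C@H](Cc1cc(OCc2ccccc2)cc(OCc2ccccc2)c1)OC(C)=O | intermediate
21 | (R)-4-acetoxy-5-[3,5-bis(benzyloxy)phenyl]pentanoic acid | OC(=O)CC[C@H](Cc1cc(OCc2ccccc2)cc(OCc2ccccc2)c1)OC(C)=O | intermediate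
22 | 1,3-dioxoisoindolin-2-yl (R)-4-acetoxy-5-[3,5-bis(benzyloxy)phenyl]pentanoate | O=C(CC[C@H](Cc1cc(OCc2ccccc2)cc(OCc2ccccc2)c1)OC(C)=O)ON1C(=O)c2ccccc2C1=O | intermediate
23 | (2R,7R)-1-[3,5-bis(benzyloxy)phenyl]-7-(tert-butyldimethylsilyloxy)-8-oxotridecan-2-yl acetate | CCCCCC(=O)[C@H](O[Si](C)(C)C(C)(C)C)CCCC[C@H](Cc1cc(OCc2ccccc2)cc(OCc2ccccc2)c1)OC(C)=O | intermediate
24 | (2R,7R)-1-[3,5-bis(benzyloxy)phenyl]-7-hydroxy-8-oxotridecan-2-yl acetate | CCCCCC(=O)[C@H](O)CCCC[C@H](Cc1cc(OCc2ccccc2)cc(OCc2ccccc2)c1)OC(C)=O | intermediate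
25 | (2R,7R)-1-(3,5-dihydroxyphenyl)-7-hydroxy-8-oxotridecan-2-yl acetate | CCCCCC(=O)[C@H](O)CCCC[C@H](Cc1cc(O)cc(O)c1)OC(C)=O | target

**Step count and risks**

Total step count: 16. Longest linear sequence: 11 steps (1 to 25 through steps 6–16); the ketol half joins after 5 steps.

Steps most likely to fail:

1. Step 14. The two alike primary radicals may mostly homodimerise, or be reduced to the alkanes before nickel captures them, so that little cross-coupled chain forms. The fallback sets out from acid 21 and comes back at 23. It makes the same C4–C5 bond by a nickel-catalysed decarboxylative Negishi alkyl–alkyl coupling, in which only one partner is a radical precursor.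
   - Acid 21 is esterified with N-hydroxypyridine-2-thione and DCC to the Barton ester 2-thioxopyridin-1(2H)-yl (R)-4-acetoxy-5-[3,5-bis(benzyloxy)phenyl]pentanoate F1.
   - Irradiation of this ester with a tungsten lamp in the presence of iodoform (Barton iododecarboxylation) gives the primary iodide (S)-1-[3,5-bis(benzyloxy)phenyl]-4-iodobutan-2-yl acetate F2. The descriptor changes only because iodine raises the CIP rank of the chain; the centre is untouched.
   - Iodine–zinc exchange with Et2Zn and catalytic CuI gives the dialkylzinc bis[(S)-3-acetoxy-4-[3,5-bis(benzyloxy)phenyl]butyl]zinc F3.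
   - Coupling of this zinc reagent with phthalimide ester 9 under NiCl2·glyme and 4,4'-di-tert-butyl-2,2'-bipyridine in THF/DMF at rt should give 23.

2. Step 9. The aryl Grignard reagent may add to the methyl ester, or magnesium bromide may open the epoxide to a bromohydrin before the copper species delivers the aryl group. The fallback sets out from 14 and comes back at 17. It replaces the ester by a terminal alkene as a latent carboxyl and the Grignard reagent by an aryllithium; the stereocentre then comes from a bought epoxide.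
   - Bromine–lithium exchange on 14 (n-BuLi, THF, −78 °C) gives 3,5-bis(benzyloxy)phenyllithium F4.
   - With BF3·OEt2 this opens bought (R)-2-(but-3-en-1-yl)oxirane (C=CCC[C@@H]1CO1) at its CH2 to give (R)-1-[3,5-bis(benzyloxy)phenyl]hex-5-en-2-ol F5.
   - Lemieux–Johnson cleavage (OsO4 cat., NaIO4, 2,6-lutidine, dioxane/H2O) gives the aldehyde, which closes to the lactol (5R)-5-[3,5-bis(benzyloxy)benzyl]tetrahydrofuran-2-ol F6.
   - Oxidation of the lactol with catalytic TEMPO and PhI(OAc)2 in CH2Cl2 gives lactone 17.

3. Step 11. The γ-hydroxy allyl ester may close back to the lactone, expelling allyl alcohol, faster than it is acetylated, returning 17. The fallback sets out from 17 and comes back at 21. It avoids any γ-hydroxy ester by taking the carboxyl carbon down to the alcohol level while the acetate is installed.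
   - LiAlH4 reduction of 17 gives (R)-5-[3,5-bis(benzyloxy)phenyl]pentane-1,4-diol F7.
   - Selective silylation of the primary hydroxyl (TBSCl, imidazole, CH2Cl2, −20 °C) gives (R)-1-[3,5-bis(benzyloxy)phenyl]-5-(tert-butyldimethylsilyloxy)pentan-2-ol F8.
   - Acetylation (Ac2O, pyridine, DMAP) gives (R)-1-[3,5-bis(benzyloxy)phenyl]-5-(tert-butyldimethylsilyloxy)pentan-2-yl acetate F9.
   - HF·pyridine removes the primary silyl ether to give (R)-1-[3,5-bis(benzyloxy)phenyl]-5-hydroxypentan-2-yl acetate F10.
   - Dess–Martin periodinane gives the aldehyde (R)-1-[3,5-bis(benzyloxy)phenyl]-5-oxopentan-2-yl acetate F11.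
   - Pinnick oxidation (NaClO2, NaH2PO4, 2-methyl-2-butene, t-BuOH/H2O) gives acid 21.

**Further compounds**

F1 | step 14 | 2-thioxopyridin-1(2H)-yl (R)-4-acetoxy-5-[3,5-bis(benzyloxy)phenyl]pentanoate | S=c1ccccn1OC(=O)CC[C@H](Cc1cc(OCc2ccccc2)cc(OCc2ccccc2)c1)OC(C)=O
F2 | step 14 | (S)-1-[3,5-bis(benzyloxy)phenyl]-4-iodobutan-2-yl acetate | ICC[C@H](Cc1cc(OCc2ccccc2)cc(OCc2ccccc2)c1)OC(C)=O
F3 | step 14 | bis[(S)-3-acetoxy-4-[3,5-bis(benzyloxy)phenyl]butyl]zinc | [Zn](CC[C@H](Cc1cc(OCc2ccccc2)cc(OCc2ccccc2)c1)OC(C)=O)CC[C@H](Cc1cc(OCc2ccccc2)cc(OCc2ccccc2)c1)OC(C)=O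
F4 | step 9 | 3,5-bis(benzyloxy)phenyllithium | [Li]c1cc(OCc2ccccc2)cc(OCc2ccccc2)c1
F5 | step 9 | (R)-1-[3,5-bis(benzyloxy)phenyl]hex-5-en-2-ol | C=CCC[C@@H](O)Cc1cc(OCc2ccccc2)cc(OCc2ccccc2)c1
F6 | step 9 | (5R)-5-[3,5-bis(benzyloxy)benzyl]tetrahydrofuran-2-ol | OC1CC[C@H](Cc2cc(OCc3ccccc3)cc(OCc3ccccc3)c2)O1
F7 | step 11 | (R)-5-[3,5-bis(benzyloxy)phenyl]pentane-1,4-diol | OCCC[C@@H](O)Cc1cc(OCc2ccccc2)cc(OCc2ccccc2)c1
F8 | step 11 | (R)-1-[3,5-bis(benzyloxy)phenyl]-5-(tert-butyldimethylsilyloxy)pentan-2-ol | CC(C)(C)[Si](C)(C)OCCC[C@@H](O)Cc1cc(OCc2ccccc2)cc(OCc2ccccc2)c1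
F9 | step 11 | (R)-1-[3,5-bis(benzyloxy)phenyl]-5-(tert-butyldimethylsilyloxy)pentan-2-yl acetate | CC(C)(C)[Si](C)(C)OCCC[C@H](Cc1cc(OCc2ccccc2)cc(OCc2ccccc2)c1)OC(C)=O
F10 | step 11 | (R)-1-[3,5-bis(benzyloxy)phenyl]-5-hydroxypentan-2-yl acetate | OCCC[C@H](Cc1cc(OCc2ccccc2)cc(OCc2ccccc2)c1)OC(C)=O
F11 | step 11 | (R)-1-[3,5-bis(benzyloxy)phenyl]-5-oxopentan-2-yl acetate | O=CCC[C@H](Cc1cc(OCc2ccccc2)cc(OCc2ccccc2)c1)OC(C)=O
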